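## Structural features

The target is a (12Z)-labda-12,14-diene (labdane locants throughout). It is a trans-fused decalin: ring A carries the gem-dimethyl group at C4, ring B the angular methyl C20 at C10, and C9 bears a (2Z)-3-methylpenta-2,4-dienyl chain (C11–C16). Six stereocentres, C5 to C10, run without a break round ring B; C8 (a tertiary carbinol carrying C17) and C10 are fully substituted and flank C9. In the required enantiomer (5R,6S,7R,8R,9S,10R), C20, C17, the C11 arm and the C7 acetoxy group lie on one face, and H5, the C6 hydroxyl and the C8 hydroxyl on the other. The three oxygens are therefore equatorial and mutually trans, and C17 is axial and syn to C20. The fragile parts are the conjugated Z-diene (acid-induced isomerisation or cyclisation onto the C8 hydroxyl, peracids, radicals), the tertiary alcohol (dehydration) and the single acetate between two free hydroxyls (acyl migration or loss under base). The real difficulty is the congested C8–C9–C10 triad with its two quaternary carbons, together with the differentiation of three neighbouring oxygens of which only O7 is acylated. Ring B can be opened at C7–C8 and C9–C10. C7–C6–C5–C10 then becomes a diene resting on the ring A alkene, and C8–C9 a trisubstituted enal whose E geometry already encodes the cis relation of C17 and C11. Its formyl carbon can later be exchanged for the C8 oxygen with retention, and the C5=C6 alkene it leaves behind serves to set the ring fusion.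

## Logic of the disconnections

22 ⇒ 21. The C13–C14 bond is cut, removing the terminal vinyl group. The diene is the most sensitive function, so it is made last. What remains is a Z-iodoalkene, which is robust. The forward coupling must proceed with retention at C13 under neutral conditions, because the diol monoacetate is already free.

21 ⇒ 20 ⇒ 19. The two O–Si bonds (O6, O8) are restored and the C12=C13 bond is cut to an aldehyde. This removes the only stereodefined alkene. The forward olefination must be Z-selective with an α-iodo ylide and must tolerate the acetate. The silyl group on O8 is kept until after this step so that C12 stays a free aldehyde and does not close to a lactol.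

19 ⇒ 18 ⇒ 17. No skeletal bond is cut; C12 is taken back to the alcohol and then to its benzyl ether. O12 is carried as a benzyl ether and not as a second silyl ether because the silyl ether on O7 must be removed alone earlier in the route. Hydrogenolysis is possible exactly here, the one stage with no C=C bond in the molecule.

17 ⇒ 16 ⇒ 15. The O7–acyl bond and then the C7–H bond are cut. Because O6 and O8 are silylated in 16, acetylation needs no selectivity. The C7 carbinol comes from a ketone, which demands hydride delivery from the face anti to the axial C17 methyl.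

15 ⇒ 13 ⇒ 12. The C6–O bond is cut (enol silane oxidation). A C7 ketone can only enolise toward C6 because C8 is quaternary, so regiochemistry is automatic. The forward step needs attack anti to C20 and transfer of the silyl group to the new oxygen.

12 ⇒ 11 ⇒ 9 ⇒ 8. C7 is returned to the alcohol oxidation level and the C8–O bond is traced back to a C8–CHO bond. This turns the tertiary carbinol into a quaternary carbon that a cycloaddition can build. The forward oxidative rearrangement must migrate the tertiary carbon with retention and needs a substrate with no alkene.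

8 ⇒ 7. The C5–H and C6–H bonds are removed to give the C5=C6 alkene. The forward hydrogenation must give the trans fusion on an alkene flanked by two quaternary carbons.

7 ⇒ 2 + 6. The C7–C8 and C9–C10 bonds are cut, opening ring B. The problem falls into a ring A diene and an acyclic enal, each one or two steps from commerce, and four stereocentres (C7–C10) are traced back to one catalyst and two alkene geometries. The forward cycloaddition must join two fully substituted carbons to their partners with regio-, endo- and facial control.

2 ⇒ 1; 6 ⇒ 4 + 5; 4 ⇒ 3. The O–Si bond of the dienol ether is cut to the parent aldehyde. The C8=C9 bond of the enal is cut to an aldehyde and a formyl-stabilised ylide, and the aldehyde is taken back to its alcohol. All three ends (1, 3, 5) are commercial; the demands are E geometry in both 2 and 6.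

## Other disconnections considered

Alternative 1: The cut runs through C5–C10 and C8–C9, so both rings come from one open-chain triene, A1. A1 is an N-enoyl oxazolidinone whose β,β-disubstituted alkene (C9=C10) is tethered through C1–C4 to a 1-methyl-1-silyloxydiene (C5–C8). The forward key step is an intramolecular Diels–Alder reaction, run with a chiral Lewis acid chelated by the imide, to the trans-decalin A2.
- In its favour: two rings, the trans fusion and the C8 oxygen are obtained directly, so neither an alkene hydrogenation nor a formyl-to-oxygen exchange is needed. On these two points it is better than the chosen plan. The C6=C7 alkene of A2 is also a natural precursor of the trans-6,7-diol.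
- Against it: the diene terminus C8 is 1,1-disubstituted, so either the methyl or the silyloxy group must point inward in the reactive s-cis conformer. The C8 configuration depends on making the enol silane with oxygen inside, from a methyl ketone that prefers to enolise kinetically toward its methyl group. The dienophile is a poor one. In A2 the carbon on C9 is C11 at the acid level, so the whole C12–C16 diene must still be attached and C11 reduced to a methylene. O6 and O7 would emerge from the alkene undifferentiated.
- Comparison: both plans create the two quaternary carbons in the key step (equal). The intramolecular version profits from the tether, the chosen one from a strongly polarised diene/dienophile pair. The chosen precursors are one and two steps from commerce, against an estimated eight to ten for A1 with its three defined alkenes.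

Alternative 2: The cut is made in ring A, at C1–C10 and C4–C5, giving the quinone A3 as a ready-made ring B and the diene A4. The forward key step is an oxazaborolidinium-catalysed quinone Diels–Alder reaction to the cis-fused ene-dione A5, in which the CH2 terminus of A4 would bond to the methyl-bearing quinone carbon (C10).
- In its favour: A3 and A4 are both commercial, so the key step would be the first step (better than the chosen plan). Quinones are the best-established dienophiles for this catalyst class (better precedent). The quaternary C10 is set with absolute control, and A5 already carries oxygen at C6 and a handle at C9.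
- Against it: A4 has a Z-methyl group on its terminus, which makes the s-cis conformer very unfavourable; such dienes are sluggish and prone to acid-induced isomerisation. Only C10 is set for good: C5 must be epimerised to the trans fusion and C8 and C9 are still trigonal. C9 arrives as a ketone next to the quaternary C10, so the side chain must be added to a neopentyl-type carbonyl and the resulting oxygen removed with control of C9. The C2=C3 alkene is superfluous.
- Comparison: the two cycloadditions are of the same mechanistic type. The chosen one forms the more hindered bonds but uses an electronically activated diene and fixes C7–C10 together with the first two side-chain carbons. The sequence after A5 is expected to be clearly longer than the thirteen steps that follow the chosen key step.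

Alternative 3: Only the C9–C10 bond is cut. Ring A, C5 and C6–C8 with C17 come from the chiral-pool ketone A6, which would be elaborated into the hydroxy enoate A7 by asymmetric dihydroxylation of its side-chain alkene, acetonide formation and addition of a three-carbon ester unit to the methyl ketone. The forward key step is hydrogen-atom transfer from an iron hydride to C1 of the ring alkene, 6-exo addition of the tertiary C10 radical to the enoate β-carbon C9, and reduction of the resulting α-ester radical, giving the trans-decalin A8.
- In its favour: A8 holds all six ring stereocentres and all three oxygens of the target with C11 and C12 attached, a level the chosen plan reaches only nine steps after its cycloaddition. It is better than the chosen plan in the stereochemical content of the key product and probably in overall step count. Radical conjugate cyclisations of this kind are well established for congested quaternary centres and tolerate a free tertiary alcohol.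
- Against it: C8 must be set by addition to a ketone next to the dioxolane, where Felkin and chelation control point in opposite directions. C10 and C9 are controlled only by the conformation of the cyclisation transition state, which must accommodate a trans-fused dioxolane that resists the gauche C5–C6–C7–C8 arrangement. O6 and O7 are released together from the acetonide, so selective acetylation of O7 would have to be solved, whereas the chosen plan differentiates them by order of introduction. Enantiopure A6 is far more costly than the racemate.
- Comparison: absolute configuration rests there on the chiral pool plus a reagent-controlled dihydroxylation and here on one catalytic cycloaddition (equal in principle). The radical closure forms one congested bond where the cycloaddition must form two. This is the strongest of the three alternatives and would be preferred if the diastereoselectivity of the cyclisation and the O6/O7 differentiation could be relied upon.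

Key step: step 4

Remark: labdane locants are used for all bicyclic compounds; "syn" and "anti" mean on the same or the opposite face of ring B as C20.
Assumption: 1 is bought as the flavour-grade article of commerce; if it had to be made, a one-carbon Wittig homologation of the next lower commercial aldehyde would add two routine steps.
Assumption: the (R)-configured oxazaborolidinium ion is taken to leave open the C8-Si/C9-Re face of the bound enal, as the formyl C–H···O binding model predicts for 2-substituted enals; should the sense be opposite, the mirror-image catalyst is used with no other change.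

Step 1
Reactants: 1 2-(2,6,6-trimethylcyclohex-1-en-1-yl)acetaldehyde
Product: 2 (E)-2-[2-(tert-butyldimethylsilyloxy)ethenyl]-1,3,3-trimethylcyclohexene
Conditions: TBSOTf, Et3N, CH2Cl2, 0 °C → rt
Reagents that add atoms: tert-butyldimethylsilyl trifluoromethanesulfonate (TBSOTf), CC(C)(C)[Si](C)(C)OS(=O)(=O)C(F)(F)F
Why: Soft enolisation and O-silylation of an aldehyde; the CH2 group is both α to the carbonyl and allylic, so the conjugated dienol silyl ether is the only enol silane that can form. The bulky trimethylcyclohexenyl group should favour the E isomer; any Z isomer is inert in step 4 and can be removed or equilibrated with a trace of iodine.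

Step 2
Reactants: 3 3-(benzyloxy)propan-1-ol
Product: 4 3-(benzyloxy)propanal
Conditions: PhI(OAc)2, 2,2,6,6-tetramethylpiperidin-1-oxyl (10 mol%), CH2Cl2, rt
Reagents that add atoms: none
Why: Nitroxyl-catalysed oxidation of a primary alcohol stops at the aldehyde, and its neutral medium avoids β-elimination of the benzyloxy group; 4 is used without storage.

Step 3
Reactants: 4 3-(benzyloxy)propanal; 5 2-(triphenylphosphoranylidene)propanal
Product: 6 (E)-5-(benzyloxy)-2-methylpent-2-enal
Conditions: toluene, 80 °C
Reagents that add atoms: none
Why: Wittig olefination with a formyl-stabilised ylide gives the (E)-2-methyl enal under thermodynamic control of the oxaphosphetane; the product enal is much less electrophilic than 4, so a second olefination should be minor.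

Step 4
Reactants: 2 (E)-2-[2-(tert-butyldimethylsilyloxy)ethenyl]-1,3,3-trimethylcyclohexene; 6 (E)-5-(benzyloxy)-2-methylpent-2-enal
Product: 7 (7S,8R,9S,10S)-12-(benzyloxy)-7-(tert-butyldimethylsilyloxy)-13,14,15,16-tetranorlabd-5-ene-8-carbaldehyde
Conditions: (R)-1-(2-methylphenyl)-3,3-diphenyltetrahydro-1H,3H-pyrrolo[1,2-c][1,3,2]oxazaborole (20 mol%), (CF3SO2)2NH (16 mol%), CH2Cl2, −78 → −40 °C; Et3N quench
Reagents that add atoms: none
Why: The protonated oxazaborolidine binds the formyl oxygen of 6 at boron, lowers the enal LUMO and lets the electron-rich dienol silyl ether 2 add in a concerted but asynchronous [4+2] cycloaddition in which the C9–C10 bond leads and the C7–C8 bond follows; the closest known reaction type is the oxazaborolidinium-catalysed Diels–Alder reaction of 2-substituted enals with alkyl- and silyloxy-dienes. Ring B is closed by this intermolecular [4+2] annulation onto the C5=C10 alkene of ring A, both σ-bonds forming suprafacially on each partner. Regiochemistry follows from the donor oxygen on C7, which puts the largest HOMO coefficient on C10 and pairs it with the enal β-carbon C9. The relative configuration of C8 and C9 (C17 cis to C11) is the E geometry of 6 carried through the suprafacial addition. C7 and C10 are set relative to them by the formyl-endo transition state: the outside silyloxy group of the E-dienol ether ends cis to the formyl group and the inside methyl C20 ends cis to C17 and C11, and this mode is also the less crowded one because it places H9 and not the C11 chain under the C4/C5 region of the diene. The absolute configuration comes from the catalyst, whose aryl group covers one face of the bound s-trans enal so that 2 adds to the C8-Si/C9-Re face and (7S,8R,9S,10S)-7 results. The step needs cycloaddition at C=C in preference to Mukaiyama-type addition at the formyl carbon and needs the enol silane to survive the acid; the shielding of the boron-bound carbonyl, the bulk of the silyl group, the slight excess of oxazaborolidine over (CF3SO2)2NH and the low temperature are meant to secure this. Because two quaternary carbons (C8 and C10) are created, this is the most demanding step of the route.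

Step 5
Reactants: 7 (7S,8R,9S,10S)-12-(benzyloxy)-7-(tert-butyldimethylsilyloxy)-13,14,15,16-tetranorlabd-5-ene-8-carbaldehyde
Product: 8 (5R,7S,8R,9S,10R)-12-(benzyloxy)-7-(tert-butyldimethylsilyloxy)-13,14,15,16-tetranorlabdane-8-carbaldehyde
Conditions: Mn(dpm)3 (10 mol%), PhSiH3, t-BuOOH, i-PrOH/hexane, rt
Reagents that add atoms: none
Why: Hydrogen-atom-transfer hydrogenation: the manganese hydride gives H• to C6, and the tertiary C5 radical takes its hydrogen on the face anti to C20 and the axial C4 methyl, which leads to the more stable trans-fused decalin (C5 R). The hindered aldehyde, the silyl ether and the benzyl ether are not expected to react under these radical conditions.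

Step 6
Reactants: 8 (5R,7S,8R,9S,10R)-12-(benzyloxy)-7-(tert-butyldimethylsilyloxy)-13,14,15,16-tetranorlabdane-8-carbaldehyde
Product: 9 (5R,7S,8R,9S,10R)-12-(benzyloxy)-7-(tert-butyldimethylsilyloxy)-13,14,15,16-tetranorlabdan-8-yl formate
Conditions: mCPBA, NaHCO3, CH2Cl2, 0 °C → rt
Reagents that add atoms: 3-chloroperoxybenzoic acid (mCPBA), OOC(=O)c1cccc(Cl)c1
Why: Baeyer–Villiger oxidation of an α-quaternary aldehyde: in the Criegee adduct the tertiary C8 migrates in preference to hydrogen and with retention, so the formyl carbon is exchanged for oxygen on the face anti to C20. No alkene is left to be epoxidised.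

Step 7
Reactants: 9 (5R,7S,8R,9S,10R)-12-(benzyloxy)-7-(tert-butyldimethylsilyloxy)-13,14,15,16-tetranorlabdan-8-yl formate
Product: 11 (5R,7S,8R,9S,10R)-12-(benzyloxy)-13,14,15,16-tetranorlabdane-7,8-diol, via 7-silyloxy-8-ol 10 (not isolated)
Conditions: K2CO3 (cat.), MeOH, rt; concentrate; Bu4NF, THF, 50 °C
Reagents that add atoms: none
Why: Transesterification removes the formate at once, and fluoride then cleaves the hindered secondary silyl ether. The benzyl ether is inert to both, which is the reason O12 is not carried as a silyl ether.

Step 8
Reactants: 11 (5R,7S,8R,9S,10R)-12-(benzyloxy)-13,14,15,16-tetranorlabdane-7,8-diol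
Product: 12 (5R,8R,9S,10R)-12-(benzyloxy)-8-hydroxy-13,14,15,16-tetranorlabdan-7-one
Conditions: IBX, DMSO, rt
Reagents that add atoms: none
Why: Hypervalent-iodine oxidation of the axial secondary C7 alcohol; 2-iodoxybenzoic acid converts 1,2-diols to α-ketols without C–C cleavage and cannot oxidise the tertiary C8 alcohol.

Step 9
Reactants: 12 (5R,8R,9S,10R)-12-(benzyloxy)-8-hydroxy-13,14,15,16-tetranorlabdan-7-one
Product: 13 (5R,8R,9S,10R)-12-(benzyloxy)-7,8-bis(triethylsilyloxy)-13,14,15,16-tetranorlabd-6-ene
Conditions: TESOTf (3.5 equiv), Et3N, CH2Cl2, 0 °C → rt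
Reagents that add atoms: triethylsilyl trifluoromethanesulfonate (TESOTf), CC[Si](CC)(CC)OS(=O)(=O)C(F)(F)F
Why: Silyl triflate and amine silylate the tertiary alcohol and convert the ketone to its enol silane in one operation. C8 has no hydrogen, so only the C6=C7 enol ether can form.

Step 10
Reactants: 13 (5R,8R,9S,10R)-12-(benzyloxy)-7,8-bis(triethylsilyloxy)-13,14,15,16-tetranorlabd-6-ene
Product: 15 (5R,6S,8R,9S,10R)-12-(benzyloxy)-6,8-bis(triethylsilyloxy)-13,14,15,16-tetranorlabdan-7-one, via silyloxy epoxide 14 (not isolated)
Conditions: mCPBA, NaHCO3, CH2Cl2, −20 → 0 °C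
Reagents that add atoms: 3-chloroperoxybenzoic acid (mCPBA), OOC(=O)c1cccc(Cl)c1
Why: Rubottom oxidation: the peracid epoxidises the enol silane on the face anti to the axial methyls C20 and C17, the silyloxy epoxide opens, and the silyl group moves to the new oxygen. The equatorial C6 oxygen (C6 S) is thus introduced already protected.

Step 11
Reactants: 15 (5R,6S,8R,9S,10R)-12-(benzyloxy)-6,8-bis(triethylsilyloxy)-13,14,15,16-tetranorlabdan-7-one
Product: 16 (5R,6S,7R,8R,9S,10R)-12-(benzyloxy)-6,8-bis(triethylsilyloxy)-13,14,15,16-tetranorlabdan-7-ol
Conditions: NaBH4, MeOH/THF, −20 → 0 °C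
Reagents that add atoms: none
Why: Hydride reduction of a hindered cyclohexanone: axial attack on the face anti to the axial C17 methyl should give the equatorial alcohol on the C20 face (C7 R), correcting the configuration created in step 4. The low temperature limits 1,2-silyl migration.

Step 12
Reactants: 16 (5R,6S,7R,8R,9S,10R)-12-(benzyloxy)-6,8-bis(triethylsilyloxy)-13,14,15,16-tetranorlabdan-7-ol
Product: 17 (5R,6S,7R,8R,9S,10R)-12-(benzyloxy)-6,8-bis(triethylsilyloxy)-13,14,15,16-tetranorlabdan-7-yl acetate
Conditions: Ac2O, Et3N, 4-(dimethylamino)pyridine, CH2Cl2, rt → 40 °C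
Reagents that add atoms: acetic anhydride, CC(=O)OC(C)=O
Why: Nucleophile-catalysed acylation; O7 is the only free hydroxyl, so the acetate is placed without any selectivity problem.

Step 13
Reactants: 17 (5R,6S,7R,8R,9S,10R)-12-(benzyloxy)-6,8-bis(triethylsilyloxy)-13,14,15,16-tetranorlabdan-7-yl acetate
Product: 18 (5R,6S,7R,8R,9S,10R)-12-hydroxy-6,8-bis(triethylsilyloxy)-13,14,15,16-tetranorlabdan-7-yl acetate
Conditions: H2 (1 atm), Pd/C, EtOAc, rt
Reagents that add atoms: none
Why: Hydrogenolysis of the benzyl ether; the molecule has no alkene at this stage, and in ethyl acetate the silyl ethers and the acetate are stable.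

Step 14
Reactants: 18 (5R,6S,7R,8R,9S,10R)-12-hydroxy-6,8-bis(triethylsilyloxy)-13,14,15,16-tetranorlabdan-7-yl acetate
Product: 19 (5R,6S,7R,8R,9S,10R)-12-oxo-6,8-bis(triethylsilyloxy)-13,14,15,16-tetranorlabdan-7-yl acetate
Conditions: DMP (1,1,1-triacetoxy-1,2-benziodoxol-3(1H)-one), NaHCO3, CH2Cl2, rt
Reagents that add atoms: none
Why: Buffered periodinane oxidation of the primary alcohol to the aldehyde; the silyl group on O8 prevents lactol formation with C12.

Step 15
Reactants: 19 (5R,6S,7R,8R,9S,10R)-12-oxo-6,8-bis(triethylsilyloxy)-13,14,15,16-tetranorlabdan-7-yl acetate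
Product: 20 (5R,6S,7R,8R,9S,10R,12Z)-13-iodo-6,8-bis(triethylsilyloxy)-14,15-dinorlabd-12-en-7-yl acetate
Conditions: EtPPh3I, n-BuLi, THF, rt; I2, −78 °C; NaN(SiMe3)2, −78 → −20 °C; then 19, −78 °C
Reagents that add atoms: ethyltriphenylphosphonium iodide, CC[P+](c1ccccc1)(c1ccccc1)c1ccccc1.[I-]; iodine, II
Why: Iodo-Wittig olefination of the Stork–Zhao type: the unstabilised α-iodoethylidene ylide adds under kinetic control through the oxaphosphetane that keeps iodine cis to the C11 chain, giving the (Z)-iodoalkene. The hindered acetate should survive the short exposure at −78 °C.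

Step 16
Reactants: 20 (5R,6S,7R,8R,9S,10R,12Z)-13-iodo-6,8-bis(triethylsilyloxy)-14,15-dinorlabd-12-en-7-yl acetate
Product: 21 (5R,6S,7R,8R,9S,10R,12Z)-6,8-dihydroxy-13-iodo-14,15-dinorlabd-12-en-7-yl acetate
Conditions: HF·pyridine, pyridine, THF, 0 °C → rt
Reagents that add atoms: none
Why: Buffered fluoride cleavage of both triethylsilyl ethers (secondary O6 and tertiary O8); the weakly acidic medium avoids acetate migration, and the acid-sensitive diene is not yet present.

Step 17
Reactants: 21 (5R,6S,7R,8R,9S,10R,12Z)-6,8-dihydroxy-13-iodo-14,15-dinorlabd-12-en-7-yl acetate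
Product: 22 (5R,6S,7R,8R,9S,10R,12Z)-6,8-dihydroxylabda-12,14-dien-7-yl acetate
Conditions: tributyl(vinyl)stannane, Pd(PPh3)4 (5 mol%), CuI, DMF, 40 °C
Reagents that add atoms: tributyl(vinyl)stannane, C=C[Sn](CCCC)(CCCC)CCCC
Why: Stille coupling: oxidative addition of zerovalent palladium to the C–I bond and reductive elimination both occur with retention, so the vinyl group takes the place of iodine cis to C11 (12Z). The neutral conditions leave the diol monoacetate and the new diene untouched.

## Compound list

1 | 2-(2,6,6-trimethylcyclohex-1-en-1-yl)acetaldehyde | CC1=C(CC=O)C(C)(C)CCC1 | starting material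
2 | (E)-2-[2-(tert-butyldimethylsilyloxy)ethenyl]-1,3,3-trimethylcyclohexene | CC1=C(/C=C/O[Si](C)(C)C(C)(C)C)C(C)(C)CCC1 | intermediate
3 | 3-(benzyloxy)propan-1-ol | OCCCOCc1ccccc1 | starting material
4 | 3-(benzyloxy)propanal | O=CCCOCc1ccccc1 | intermediate
5 | 2-(triphenylphosphoranylidene)propanal | CC(C=O)=P(c1ccccc1)(c1ccccc1)c1ccccc1 | starting material
6 | (E)-5-(benzyloxy)-2-methylpent-2-enal | O=C/C(C)=C/CCOCc1ccccc1 | intermediate
7 | (7S,8R,9S,10S)-12-(benzyloxy)-7-(tert-butyldimethylsilyloxy)-13,14,15,16-tetranorlabd-5-ene-8-carbaldehyde (formyl and silyloxy anti, C17 and C11 syn to C20) | c1ccccc1COCC[C@@H]1[C@@](C)(C=O)[C@@H](O[Si](C)(C)C(C)(C)C)C=C2C(C)(C)CCC[C@]21C | intermediate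
8 | (5R,7S,8R,9S,10R)-12-(benzyloxy)-7-(tert-butyldimethylsilyloxy)-13,14,15,16-tetranorlabdane-8-carbaldehyde | c1ccccc1COCC[C@@H]1[C@@](C)(C=O)[C@@H](O[Si](C)(C)C(C)(C)C)C[C@@H]2C(C)(C)CCC[C@]21C | intermediate
9 | (5R,7S,8R,9S,10R)-12-(benzyloxy)-7-(tert-butyldimethylsilyloxy)-13,14,15,16-tetranorlabdan-8-yl formate | c1ccccc1COCC[C@@H]1[C@@](C)(OC=O)[C@@H](O[Si](C)(C)C(C)(C)C)C[C@@H]2C(C)(C)CCC[C@]21C | intermediate
10 | (5R,7S,8R,9S,10R)-12-(benzyloxy)-7-(tert-butyldimethylsilyloxy)-13,14,15,16-tetranorlabdan-8-ol | c1ccccc1COCC[C@@H]1[C@@](C)(O)[C@@H](O[Si](C)(C)C(C)(C)C)C[C@@H]2C(C)(C)CCC[C@]21C | intermediate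
11 | (5R,7S,8R,9S,10R)-12-(benzyloxy)-13,14,15,16-tetranorlabdane-7,8-diol | c1ccccc1COCC[C@@H]1[C@@](C)(O)[C@@H](O)C[C@@H]2C(C)(C)CCC[C@]21C | intermediate
12 | (5R,8R,9S,10R)-12-(benzyloxy)-8-hydroxy-13,14,15,16-tetranorlabdan-7-one | c1ccccc1COCC[C@@H]1[C@@](C)(O)C(=O)C[C@@H]2C(C)(C)CCC[C@]21C | intermediate
13 | (5R,8R,9S,10R)-12-(benzyloxy)-7,8-bis(triethylsilyloxy)-13,14,15,16-tetranorlabd-6-ene | c1ccccc1COCC[C@@H]1[C@@](C)(O[Si](CC)(CC)CC)C(O[Si](CC)(CC)CC)=C[C@@H]2C(C)(C)CCC[C@]21C | intermediate
14 | (5R,6S,7R,8R,9S,10R)-12-(benzyloxy)-6,7-epoxy-7,8-bis(triethylsilyloxy)-13,14,15,16-tetranorlabdane (epoxide anti to C20) | c1ccccc1COCC[C@@H]1[C@@](C)(O[Si](CC)(CC)CC)[C@@]3(O[Si](CC)(CC)CC)O[C@H]3[C@@H]2C(C)(C)CCC[C@]21C | intermediate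
15 | (5R,6S,8R,9S,10R)-12-(benzyloxy)-6,8-bis(triethylsilyloxy)-13,14,15,16-tetranorlabdan-7-one | c1ccccc1COCC[C@@H]1[C@@](C)(O[Si](CC)(CC)CC)C(=O)[C@@H](O[Si](CC)(CC)CC)[C@@H]2C(C)(C)CCC[C@]21C | intermediate
16 | (5R,6S,7R,8R,9S,10R)-12-(benzyloxy)-6,8-bis(triethylsilyloxy)-13,14,15,16-tetranorlabdan-7-ol | c1ccccc1COCC[C@@H]1[C@@](C)(O[Si](CC)(CC)CC)[C@H](O)[C@@H](O[Si](CC)(CC)CC)[C@@H]2C(C)(C)CCC[C@]21C | intermediate
17 | (5R,6S,7R,8R,9S,10R)-12-(benzyloxy)-6,8-bis(triethylsilyloxy)-13,14,15,16-tetranorlabdan-7-yl acetate | c1ccccc1COCC[C@@H]1[C@@](C)(O[Si](CC)(CC)CC)[C@H](OC(C)=O)[C@@H](O[Si](CC)(CC)CC)[C@@H]2C(C)(C)CCC[C@]21C | intermediate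
18 | (5R,6S,7R,8R,9S,10R)-12-hydroxy-6,8-bis(triethylsilyloxy)-13,14,15,16-tetranorlabdan-7-yl acetate | OCC[C@@H]1[C@@](C)(O[Si](CC)(CC)CC)[C@H](OC(C)=O)[C@@H](O[Si](CC)(CC)CC)[C@@H]2C(C)(C)CCC[C@]21C | intermediate
19 | (5R,6S,7R,8R,9S,10R)-12-oxo-6,8-bis(triethylsilyloxy)-13,14,15,16-tetranorlabdan-7-yl acetate | O=CC[C@@H]1[C@@](C)(O[Si](CC)(CC)CC)[C@H](OC(C)=O)[C@@H](O[Si](CC)(CC)CC)[C@@H]2C(C)(C)CCC[C@]21C | intermediate
20 | (5R,6S,7R,8R,9S,10R,12Z)-13-iodo-6,8-bis(triethylsilyloxy)-14,15-dinorlabd-12-en-7-yl acetate | I/C(C)=C\C[C@@H]1[C@@](C)(O[Si](CC)(CC)CC)[C@H](OC(C)=O)[C@@H](O[Si](CC)(CC)CC)[C@@H]2C(C)(C)CCC[C@]21C | intermediate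
21 | (5R,6S,7R,8R,9S,10R,12Z)-6,8-dihydroxy-13-iodo-14,15-dinorlabd-12-en-7-yl acetate | I/C(C)=C\C[C@@H]1[C@@](C)(O)[C@H](OC(C)=O)[C@@H](O)[C@@H]2C(C)(C)CCC[C@]21C | intermediate
22 | (5R,6S,7R,8R,9S,10R,12Z)-6,8-dihydroxylabda-12,14-dien-7-yl acetate (CNP0225877.2) | C=C/C(C)=C\C[C@@H]1[C@@](C)(O)[C@H](OC(C)=O)[C@@H](O)[C@@H]2C(C)(C)CCC[C@]21C | target

## Step count and least certain steps

Total: 17 steps. Longest linear sequence: 16 steps (3 → 4 → 6 → 7 → … → 22, steps 2 to 17); the diene branch contributes one step (step 1).

Step 4 (key step).
- What may go wrong: the hindered diene terminus C10 (inside methyl, strained s-cis conformer) and the trisubstituted enal may fail to meet productively. Acid-induced desilylation of 2 or Mukaiyama-type addition to the formyl carbon could then take over. Silyl transfer to the triflimide could also generate an achiral silicon Lewis acid and erode the enantioselectivity.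
- Fallback (from 2 and 6, back at 7): the cycloaddition is run without any Lewis acid at about 12 kbar in CH2Cl2 at room temperature. This removes the desilylation and Mukaiyama channels and relies on the endo preference alone. The racemic adduct is then resolved by preparative chromatography on a chiral stationary phase, the mirror-image adduct F1 being set aside.

Step 5.
- What may go wrong: the second hydrogen atom may be delivered to C5 from the C20 face, or the reaction may stall, because the axial C7 silyloxy group stands 1,3 to C5 on the face that must accept hydrogen; trans selectivity would then be lost. Partial reduction of the aldehyde by the silane is a lesser concern.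
- Fallback (from 7, back at 11): hydroxyl-directed hydrogenation. The silyl ether of 7 is removed with buffered HF·pyridine (not with basic fluoride, to avoid retro-aldol cleavage) to give the allylic alcohol F2. Hydrogenation with [Ir(cod)(PCy3)(py)]PF6 and H2 in CH2Cl2 delivers hydrogen on the face of the C7 hydroxyl, that is anti to C20, to give the trans-fused hydroxy aldehyde F3. Baeyer–Villiger oxidation (mCPBA, NaHCO3) then gives the hydroxy formate F4, and K2CO3/MeOH returns diol 11.

Step 6.
- What may go wrong: hydrogen migration in the Criegee intermediate (over-oxidation to the carboxylic acid), or slow addition of the peracid to the neopentyl-type aldehyde.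
- Fallback (from 8, back at 10): MeMgBr in THF gives the secondary carbinol F5 (either epimer serves), and DMP gives the methyl ketone F6. CF3CO3H with Na2HPO4 then effects a Baeyer–Villiger reaction in which the tertiary C8 migrates in preference to methyl, with retention, to give the tertiary acetate F7. LiAlH4 in Et2O at 0 °C cleaves this ester to 10, which is desilylated as in the second half of step 7.

Step 10 (with step 9).
- What may go wrong: incomplete enolisation toward C6, whose axial hydrogen is screened by the axial C4 methyl and C20; or loss of the silyl group during the rearrangement, leaving O6 unprotected before the reduction.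
- Fallback (from 12, back at 15): direct enolate hydroxylation. TESOTf with 2,6-lutidine at −78 °C silylates only the tertiary alcohol to give the silyloxy ketone F8. Its potassium enolate (KN(SiMe3)2, THF, −78 °C) is oxidised with 2-(phenylsulfonyl)-3-phenyloxaziridine on the face anti to C20 to give the ketol F9. TESCl and imidazole in DMF then give 15.

Step 15.
- What may go wrong: erosion of the Z:E ratio or low conversion, through decomposition of the thermally labile iodo ylide, enolisation of the aldehyde or attack on the acetate.
- Fallback (from 19, back at 22): CCl4/PPh3 converts 19 to the 1,1-dichloroalkene F10. Palladium-catalysed trans-selective monomethylation (MeZnCl, PdCl2(DPEphos), THF) replaces the chlorine trans to C11 and gives the (Z)-chloroalkene F11. Negishi vinylation of the remaining C–Cl bond with retention (vinylzinc bromide, Pd(P(t-Bu)3)2) gives the bis-silylated diene F12. A short treatment with HF·pyridine/pyridine at 0 °C then gives 22.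

## Further compounds

F1 | step 4 | (7R,8S,9R,10R)-12-(benzyloxy)-7-(tert-butyldimethylsilyloxy)-13,14,15,16-tetranorlabd-5-ene-8-carbaldehyde (mirror image of 7) | c1ccccc1COCC[C@H]1[C@](C)(C=O)[C@H](O[Si](C)(C)C(C)(C)C)C=C2C(C)(C)CCC[C@@]21C
F2 | step 5 | (7S,8R,9S,10S)-12-(benzyloxy)-7-hydroxy-13,14,15,16-tetranorlabd-5-ene-8-carbaldehyde | c1ccccc1COCC[C@@H]1[C@@](C)(C=O)[C@@H](O)C=C2C(C)(C)CCC[C@]21C
F3 | step 5 | (5R,7S,8R,9S,10R)-12-(benzyloxy)-7-hydroxy-13,14,15,16-tetranorlabdane-8-carbaldehyde | c1ccccc1COCC[C@@H]1[C@@](C)(C=O)[C@@H](O)C[C@@H]2C(C)(C)CCC[C@]21C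
F4 | step 5 | (5R,7S,8R,9S,10R)-12-(benzyloxy)-7-hydroxy-13,14,15,16-tetranorlabdan-8-yl formate | c1ccccc1COCC[C@@H]1[C@@](C)(OC=O)[C@@H](O)C[C@@H]2C(C)(C)CCC[C@]21C
F5 | step 6 | 8-(1-hydroxyethyl) analogue of 8 (1-hydroxyethyl in place of formyl, carbinol epimers) | c1ccccc1COCC[C@@H]1[C@@](C)(C(C)O)[C@@H](O[Si](C)(C)C(C)(C)C)C[C@@H]2C(C)(C)CCC[C@]21C
F6 | step 6 | 8-acetyl analogue of 8 (methyl ketone in place of formyl) | c1ccccc1COCC[C@@H]1[C@@](C)(C(C)=O)[C@@H](O[Si](C)(C)C(C)(C)C)C[C@@H]2C(C)(C)CCC[C@]21C
F7 | step 6 | (5R,7S,8R,9S,10R)-12-(benzyloxy)-7-(tert-butyldimethylsilyloxy)-13,14,15,16-tetranorlabdan-8-yl acetate | c1ccccc1COCC[C@@H]1[C@@](C)(OC(C)=O)[C@@H](O[Si](C)(C)C(C)(C)C)C[C@@H]2C(C)(C)CCC[C@]21C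
F8 | step 10 | (5R,8R,9S,10R)-12-(benzyloxy)-8-(triethylsilyloxy)-13,14,15,16-tetranorlabdan-7-one | c1ccccc1COCC[C@@H]1[C@@](C)(O[Si](CC)(CC)CC)C(=O)C[C@@H]2C(C)(C)CCC[C@]21C
F9 | step 10 | (5R,6S,8R,9S,10R)-12-(benzyloxy)-6-hydroxy-8-(triethylsilyloxy)-13,14,15,16-tetranorlabdan-7-one | c1ccccc1COCC[C@@H]1[C@@](C)(O[Si](CC)(CC)CC)C(=O)[C@@H](O)[C@@H]2C(C)(C)CCC[C@]21C
F10 | step 15 | (5R,6S,7R,8R,9S,10R)-13,13-dichloro-6,8-bis(triethylsilyloxy)-14,15,16-trinorlabd-12-en-7-yl acetate | ClC(Cl)=CC[C@@H]1[C@@](C)(O[Si](CC)(CC)CC)[C@H](OC(C)=O)[C@@H](O[Si](CC)(CC)CC)[C@@H]2C(C)(C)CCC[C@]21C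
F11 | step 15 | (5R,6S,7R,8R,9S,10R,12Z)-13-chloro-6,8-bis(triethylsilyloxy)-14,15-dinorlabd-12-en-7-yl acetate | Cl/C(C)=C\C[C@@H]1[C@@](C)(O[Si](CC)(CC)CC)[C@H](OC(C)=O)[C@@H](O[Si](CC)(CC)CC)[C@@H]2C(C)(C)CCC[C@]21C
F12 | step 15 | (5R,6S,7R,8R,9S,10R,12Z)-6,8-bis(triethylsilyloxy)labda-12,14-dien-7-yl acetate | C=C/C(C)=C\C[C@@H]1[C@@](C)(O[Si](CC)(CC)CC)[C@H](OC(C)=O)[C@@H](O[Si](CC)(CC)CC)[C@@H]2C(C)(C)CCC[C@]21C
A1 | alternative 1 | 3-[(2E,8E,10Z)-11-(tert-butyldimethylsilyloxy)-3,7,7-trimethyldodeca-2,8,10-trienoyl]oxazolidin-2-one | O=C1OCCN1C(=O)/C=C(\C)CCCC(C)(C)/C=C/C=C(/C)O[Si](C)(C)C(C)(C)C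
A2 | alternative 1 | 3-[8-(tert-butyldimethylsilyloxy)-12,13,14,15,16-pentanorlabd-6-en-11-oyl]oxazolidin-2-one, trans-fused, configured as the target at C5, C8, C9 and C10 | O=C1OCCN1C(=O)[C@@H]2[C@@](C)(O[Si](C)(C)C(C)(C)C)C=C[C@@H]3C(C)(C)CCC[C@]32C
A3 | alternative 2 | 2,6-dimethyl-1,4-benzoquinone | CC1=CC(=O)C=C(C)C1=O
A4 | alternative 2 | 4-methylpenta-1,3-diene | C=CC=C(C)C
A5 | alternative 2 | cis-fused 4,4,8,10-tetramethyloctalin-2,7-diene-6,9-dione (labdane locants) | O=C1C(C)=CC(=O)[C@H]2C(C)(C)C=CC[C@]21C
A6 | alternative 3 | (R)-α-ionone | CC(=O)/C=C/[C@@H]1C(C)(C)CCC=C1C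
A7 | alternative 3 | methyl (E)-4-hydroxy-4-[trans-2,2-dimethyl-5-(2,6,6-trimethylcyclohex-2-en-1-yl)-1,3-dioxolan-4-yl]pent-2-enoate, configured as A8 | COC(=O)/C=C/[C@@](C)(O)[C@@H]1OC(C)(C)O[C@H]1[C@@H]2C(C)(C)CCC=C2C
A8 | alternative 3 | methyl 8-hydroxy-6,7-(isopropylidenedioxy)-13,14,15,16-tetranorlabdan-12-oate, configured as the target at C5 to C10 | COC(=O)C[C@@H]1[C@@](C)(O)[C@@H]3OC(C)(C)O[C@H]3[C@@H]2C(C)(C)CCC[C@]21C
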